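The numbers in the tables come from a simulation on assumed constants; noise was put on by code.

| setting | Sunday's | Tuesday's | flask |
|---|---|---|---|
| starting material | 20 mM (fed, over 2.0 d) | 20 mM (fed, over 2.0 d) | 20 mM (fed, over 2.0 d) |
| partner | 24 mM | 48 mM | 24.0 mM |
| remark | the very flask that is asked about, followed so far | run made earlier |  |
| time |  |  | 2.0 d |

| run | time / h | starting material / % | first product / % |
|---|---|---|---|
| Sunday's | 4.00 | 8 | 2 |
| Sunday's | 8.00 | 12 | 1 |
| Sunday's | 10.0 | 19 | 2 |
| Sunday's | 15.0 | 23 | 3 |
| Tuesday's | 12.0 | 20 | 4 |
| Tuesday's | 25.0 | 23 | 7 |
| Tuesday's | 40.0 | 36 | 6 |
| Tuesday's | 50.0 | 41 | 5 |

(each reading ± 1.5 percentage points)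

1. amount of starting material at 2.0 d, in percent of the starting material charged
2. amount of first product at 2.0 d, in percent of the starting material charged
3. amount of bis adduct at 2.0 d, in percent of the starting material charged
4. amount of triple product at 2.0 d, in percent of the starting material charged

- what is said of triple product includes idle adduct
- the earlier runs were read with a standard deviation of 1.5 percentage points
- what may be going on: starting material + partner -> first product + by-product; partner + first product -> bis adduct + by-product; partner + bis adduct -> triple product + by-product; partner + triple product <-> idle adduct; first product -> decomposed reagent
- percentages count the whole charge, also what has not yet gone in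

Step 1. Start with the easy step: count what has gone in. By 15.0 h, Sunday's flask has received 31.2% of the charge and holds 23% as starting material, so 8.25% has been used.

Step 2. Divide the area under the starting-material readings by that amount. This gives the holding time, a pseudo-first-order life at the charged c(partner): 0.970 d, a reading with scatter. Take it to scale as one over c(partner).

Step 3. Define the feed balance as rate of use over rate of feed: stock, times partner left as a fraction of its charge, times dosing time, over holding time. At 1, use matches feed.

Step 4. Run the main step alone, with partner held at its charge. The end stock is 42.3%, and the balance is 0.873.

Step 5. Let partner fall. Sunday's last reading puts about 1.64 partner on each starting material used, counting what has passed first product. One pass of my own reckoning ends partner near 21.3% and averages 60.7%. The holding time stretches to 1.60 d, and the stock becomes 57.0%.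

Step 6. Add the rest. Later steps act on the stock through that partner cost, and decomposition takes no partner. The balance of 0.714 is less than 1, so use trails the feed and the stock keeps rising.

Step 7. The forecast gives 66%, 8%, 14% and 11%, and of the last two says “this rests only on partner stoichiometry”. Its starting material is higher than my 57.0%.

Step 8. The flask gives 61.1%, 9.43%, 19.8% and 6.78%.

    starting material + partner → first product + by-product (k = 0.0260 L mol⁻¹ min⁻¹)
    partner + first product → bis adduct + by-product (k = 0.120 L mol⁻¹ min⁻¹)
    partner + bis adduct → triple product + by-product (k = 0.0200 L mol⁻¹ min⁻¹)
    partner + triple product ⇌ idle adduct, settled at all times (K = 83.0 L mol⁻¹)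
    first product → decomposed reagent (k = 2.00 × 10⁻⁴ min⁻¹)

The forecast and the flask part on bis adduct, which stands 5.8 percentage points above the forecast. At 2.00 d, this flask holds 61.1% of starting material and 37.4% of its partner, so its feed balance, reckoned with the holding time read from Sunday's readings and carrying their scatter, is 0.472, less than 1. The neighbour with 96 mM of partner has the read holding time scaled to 0.242 d, and with 22.5% of starting material and 50.5% of its partner its balance, reckoned the same way, is higher than this flask's, at 0.937.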